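**Assumption:** trans-communic acid is bought as a catalogue natural product and is the limiting reagent in step 2, where the enal is used in fourfold excess and the unreacted part is recovered; (−)-β-caryophyllene is a bulk chemical.

**Numbering used:** caryophyllane atoms are unprimed (C14 = carbon on C4, C15 = exocyclic CH2 on C8); labdane atoms are primed. "Ring-trans" means C3 and C6 on opposite sides of C4=C5 (as in β-caryophyllene); "ring-cis" means the same side (as in isocaryophyllene).

## Retrosynthetic overview

1. The target is a [4+2] adduct: cutting C4–C12' and C5–C15' gives trans-communic acid (diene C12'=C13'–C14'=C15') and a ring-trans caryophyllene C14-carbonyl dienophile, the union the biosynthesis presumably uses.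
2. The ring-fusion CO2H is carried through the cycloaddition as CHO and oxidised last.
3. SeO2 oxidation of β-caryophyllene at C14 is expected to give the ring-cis enal, not the needed ring-trans one, so the ring-trans enal is generated by light in the flask and consumed by the cycloaddition.
4. Ring order: the decalin and the cyclobutane/nine-membered ring are bought intact; the cyclohexene is the only ring formed, in step 2, and it sets C4, C5 and C12' at once.

## Route

Step 1
Reactants: 1 (−)-β-caryophyllene
Product: 3 ring-cis enal, via ring-cis allylic alcohol 2 (not isolated)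
Conditions: SeO2 (2 equiv), pyridine (0.3 equiv), 1,4-dioxane, 80 °C
Reagents that add atoms: SeO2, selenium dioxide, O=[Se]=O
Why: Riley allylic oxidation: SeO2 adds to C5 of the strained trisubstituted alkene in an ene reaction that takes a C14–H, and the following [2,3]-sigmatropic shift returns oxygen to C14 anti to C6, so C4=C5 re-forms ring-cis (the same trans-to-cis ring isomerisation seen when the vinylic methyl of ten-membered germacrolides is oxidised with SeO2); the second equivalent takes the allylic alcohol on to the enal, and no stereocentre is made or touched (C1 and C9 come from the starting material).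

Step 2
Reactants: 3 ring-cis enal; 4 trans-communic acid
Product: 6 cycloadduct aldehyde, via ring-trans enal 5 (not isolated)
Conditions: hν (350 nm), degassed PhCF3, 0 °C, to the photostationary state; then trans-communic acid, BHT (cat.), concentrate to ca. 2 M, 110 °C, sealed tube, dark; enal in fourfold excess
Reagents that add atoms: none
Why: Proposed new method: n→π* excitation of the ring-cis enal gives a twisted triplet that relaxes to either alkene geometry, so a photostationary share of the strained ring-trans enal builds up (closest known reaction type: light-driven cis→trans isomerisation of medium-ring enones followed by thermal Diels–Alder trapping of the strained isomer), and on heating this isomer reacts much faster than the ring-cis one with the s-cis 12'E,14'-diene in a normal-demand Diels–Alder reaction because the cycloaddition releases the trans-cyclononene strain; C15' bonds to the β-carbon C5 and C12' to C4 (1-alkyl-diene "ortho" orientation), the diene adds to the exposed outer face of the trans-cyclononene (the face that gives natural caryophyllene oxide; sets 4S and 5S), the ring-trans geometry is copied suprafacially into the trans ring fusion, and CHO-endo approach places the C11' chain cis to CHO (12'R).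

Step 3
Reactants: 6 cycloadduct aldehyde
Product: 7 target acid CNP0330729.1
Conditions: NaClO2, NaH2PO4, 2-methyl-2-butene, t-BuOH/H2O (4:1), 0 °C → rt
Reagents that add atoms: NaClO2, sodium chlorite, [Na+].[O-]Cl=O
Why: Pinnick oxidation: HClO2 adds to the aldehyde and fragments to the acid, HOCl is trapped by 2-methyl-2-butene so the three alkenes survive, and the α-carbon is quaternary so no stereocentre can epimerise.

## Compound list

1 | (−)-β-caryophyllene, (1R,4E,9S)-4,11,11-trimethyl-8-methylidenebicyclo[7.2.0]undec-4-ene (ring-trans) | C=C1CC/C=C(C)/CC[C@@H]2[C@@H]1CC2(C)C | starting material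

2 | ring-cis allylic alcohol (14-hydroxyisocaryophyllene), [(1R,4E,9S)-11,11-dimethyl-8-methylidenebicyclo[7.2.0]undec-4-en-4-yl]methanol | C=C1CC/C=C(CO)\CC[C@@H]2[C@@H]1CC2(C)C | intermediate

3 | ring-cis enal (isocaryophyllen-14-al), (1R,4E,9S)-11,11-dimethyl-8-methylidenebicyclo[7.2.0]undec-4-ene-4-carbaldehyde (C3/C6 cis, CHO trans to C6) | C=C1CC/C=C(C=O)\CC[C@@H]2[C@@H]1CC2(C)C | intermediate

4 | trans-communic acid, (1S,4aR,5S,8aR)-1,4a-dimethyl-6-methylidene-5-[(2E)-3-methylpenta-2,4-dien-1-yl]decahydronaphthalene-1-carboxylic acid | C=C/C(C)=C/C[C@H]1C(=C)CC[C@@H]2[C@]1(C)CCC[C@]2(C)C(=O)O | starting material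

5 | ring-trans enal (β-caryophyllen-14-al), (1R,4Z,9S)-11,11-dimethyl-8-methylidenebicyclo[7.2.0]undec-4-ene-4-carbaldehyde (C3/C6 trans, CHO cis to C6) | C=C1CC/C=C(C=O)/CC[C@@H]2[C@@H]1CC2(C)C | intermediate

6 | cycloadduct aldehyde: C4 (bearing CHO) bonded to C12', C5 bonded to C15', new cyclohexene C13'=C14' with 13'-methyl; trans ring fusion, CHO cis to C6 and to the C11' chain; (1R,4S,5S,9S,12'R,4'S,5'R,9'S,10'R) | C=C1CC[C@H]2CC=C(C)[C@@H](C[C@H]3C(=C)CC[C@@H]4[C@]3(C)CCC[C@]4(C)C(=O)O)[C@]2(C=O)CC[C@@H]2[C@@H]1CC2(C)C | intermediate

7 | target CNP0330729.1: as the cycloadduct aldehyde with CO2H in place of CHO at C4; (1R,4S,5S,9S,12'R,4'S,5'R,9'S,10'R) | C=C1CC[C@H]2CC=C(C)[C@@H](C[C@H]3C(=C)CC[C@@H]4[C@]3(C)CCC[C@]4(C)C(=O)O)[C@]2(C(=O)O)CC[C@@H]2[C@@H]1CC2(C)C | target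

## Count and risks

Total step count: 3. Longest linear sequence: 3 (1 → 3 → 6 → 7).

**Step 1.** SeO2 may attack the other allylic sites (C3, C7, C9), stop at mixtures of 2 and 3, or trigger acid-induced transannular rearrangement. The fallback sets out from 1 and comes back at 3. Epoxidise 1 with mCPBA/NaHCO3 to caryophyllene oxide F1 (also purchasable). Isomerise with Al(OiPr)3 in hot toluene, which removes a C14 proton, to the exocyclic allylic alcohol F2. Transpose the hydroxyl with catalytic Ph3SiOReO3 in Et2O to the more stable primary allylic alcohol 2, then oxidise with MnO2 to 3.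

**Step 2 (most likely to fail).** The photostationary share of 5 may be small, photodeconjugation may compete, and the thermal cycloaddition may be slow or give exo, wrong-face and cis-fused isomers while 4 polymerises. The fallback sets out from 3 and comes back at 6, replacing light by a stereospecific thermal olefin inversion and heat by pressure. Reduce 3 with NaBH4/CeCl3·7H2O to 2 (isolated here). Epoxidise with VO(acac)2/t-BuOOH, which touches only the allylic-alcohol alkene, to the cis-epoxy alcohol F3. Silylate with TBSCl/imidazole to the epoxy silyl ether F4. Treat with LiPPh2 in THF and then MeI: anti opening at C5 followed by syn loss of the phosphine oxide inverts the alkene and gives the ring-trans silyl ether F5. TBAF gives the ring-trans allylic alcohol F6, and MnO2 gives pure 5. Combine 5 with 4 at 1.2 GPa in CH2Cl2 at room temperature to reach 6.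

**Step 3.** The aldehyde is neopentyl and flanked by a quaternary centre, so the oxidation may be slow and HOCl may add to the alkenes. The fallback sets out from 5 and comes back at 7, moving the oxidation ahead of the cycloaddition. Take 5 from the irradiated mixture by chromatography on AgNO3-impregnated silica (or from the step-2 fallback) and oxidise this unhindered enal with NaClO2/NaH2PO4/2-methyl-2-butene to the ring-trans acid F7. Combine F7 with 4 under 2-iodophenylboronic acid (20 mol%), 4 Å molecular sieves, CH2Cl2, 40 °C; the acyloxyboron species lowers the LUMO of the free unsaturated acid and gives 7 directly.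

## Further compounds

F1 | step 1 | (−)-caryophyllene oxide, (1R,4R,5R,9S)-4,5-epoxycaryophyll-8(15)-ene | C=C1CC[C@H]2O[C@]2(C)CC[C@@H]2[C@@H]1CC2(C)C
F2 | step 1 | (1R,5R,9S)-caryophylla-4(14),8(15)-dien-5-ol | C=C1CC[C@@H](O)C(=C)CC[C@@H]2[C@@H]1CC2(C)C
F3 | step 2 | cis-4,5-epoxy-14-hydroxycaryophyll-8(15)-ene (C3/C6 cis on the oxirane; 1R,4S,5S,9S shown, the other face isomer converges) | C=C1CC[C@@H]2O[C@]2(CO)CC[C@@H]2[C@@H]1CC2(C)C
F4 | step 2 | tert-butyldimethylsilyl ether of F3 | C=C1CC[C@@H]2O[C@]2(CO[Si](C)(C)C(C)(C)C)CC[C@@H]2[C@@H]1CC2(C)C
F5 | step 2 | ring-trans silyl ether, (1R,4Z,9S)-4-(tert-butyldimethylsilyloxymethyl)-11,11-dimethyl-8-methylidenebicyclo[7.2.0]undec-4-ene | C=C1CC/C=C(CO[Si](C)(C)C(C)(C)C)/CC[C@@H]2[C@@H]1CC2(C)C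
F6 | step 2 | ring-trans allylic alcohol (14-hydroxy-β-caryophyllene), [(1R,4Z,9S)-11,11-dimethyl-8-methylidenebicyclo[7.2.0]undec-4-en-4-yl]methanol | C=C1CC/C=C(CO)/CC[C@@H]2[C@@H]1CC2(C)C
F7 | step 3 | ring-trans acid, (1R,4Z,9S)-11,11-dimethyl-8-methylidenebicyclo[7.2.0]undec-4-ene-4-carboxylic acid | C=C1CC/C=C(C(=O)O)/CC[C@@H]2[C@@H]1CC2(C)C
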